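Moles per litre, not percent, are the unit to watch in this flask, which takes oak's reagent charge and alder's substrate charge.

| flask | substrate | reagent in the second phase | remark | time | volume of the second phase over the first |
|---|---|---|---|---|---|
| alder | 0.35 M | 0.39 M | run made earlier |  |  |
| birch | 0.35 M | 0.62 M | run made earlier |  |  |
| oak | 0.52 M | 0.28 M | run made earlier |  |  |
| flask | 0.35 M | 0.280 M |  | 2.5 h | 0.25 |

| run | time / h | target / % | substrate / % |
|---|---|---|---|
| alder | 0.167 | 8.6 | 89.4 |
| alder | 0.417 | 17.1 | 66.4 |
| alder | 1.00 | 16.0 | 40.4 |
| alder | 2.50 | 9.9 | 24.8 |
| birch | 0.167 | 12.2 | 83.7 |
| birch | 0.417 | 20.2 | 52.7 |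
| birch | 1.00 | 15.1 | 25.2 |
| birch | 2.50 | 8.0 | 12.0 |
| oak | 0.167 | 5.7 | 92.9 |
| oak | 0.417 | 11.3 | 75.7 |
| oak | 1.00 | 10.7 | 55.4 |
| oak | 2.50 | 3.7 | 42.6 |

(readings scatter by 0.3 percentage points)

- in the second phase: reagent in the second phase; everything else is in the first
- charges count per volume of the first phase; a concentration in a rate is the amount of a species over the volume of its own phase; every rate counts per litre of the first phase
- the earlier runs hold the two phases in the same ratio of volumes as the flask asked about

* time up to 2.5 h at which target stands highest
* the amount of target, in percent of the substrate charged, at that time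

Target stands highest at the moment it is made as fast as it is used up, and making goes with substrate times reagent. Two extreme versions can be solved in the head. If target is used up at a rate going with substrate times target, substrate cancels from that balance, so the concentration at the peak carries over between flasks of equal reagent charge. Call this the molar peak, the concentration of target at the top of a run at a given reagent charge. Oak's top falls between samples, so its value can only be estimated, and oak's top may stand above its highest reading, taken at 0.417 h; that reading gives 0.0588 M, which is 16.8% of this flask's charge. If instead target is lost at a rate blind to substrate, the percentage carries over, 11.3%.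

The real flask lies between, and this reckoning puts it near the upper end. From 1.00 h to 2.50 h target falls faster in oak, 0.708 h⁻¹ against 0.320 h⁻¹, a ratio of 2.21, while the mean substrate concentration stands 2.23 times higher. The peak time belongs between 0.417 h and 1.00 h, where oak's target turns.

The forecast, holding that “Target is lost quickly, faster at a higher substrate charge”, gives 14.5% at 0.65 h, lower than this reckoning's upper end.

The flask gives 16.1% at 0.678 h, when over-reacted product stands at 9.67%, under this scheme:

    substrate + target → side product (k = 9.80 × 10⁻⁴ L mol⁻¹ s⁻¹)
    reagent in the reaction phase → decomposed reagent (k = 1.80 × 10⁻⁴ s⁻¹)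
    reagent in the reaction phase ⇌ reagent in the second phase, rate k3*([reagent in the reaction phase] - [reagent in the second phase]/K3) per volume of the first phase (partition coefficient = 1.50, kL = 3.90 × 10⁻⁴ s⁻¹)
    substrate + reagent in the reaction phase → target (k = 0.00230 L mol⁻¹ s⁻¹)
    reagent in the reaction phase + target → over-reacted product (k = 0.00490 L mol⁻¹ s⁻¹)

That peak is 0.0562 M of target, against the molar peak of 0.0588 M read from oak. The neighbour charged with 1.4 M of substrate holds the same reagent charge, so the molar peak gives it 4.20%, and that flask reaches 4.71%.

The readings are calculated for substances that don't exist.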